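**Plan**
Numbering: C1 is the quaternary carbinol carrying C7H2OBz, then C2 (OBz), C3=C4, C5 (OBz), C6 (OH). The retrosynthesis cuts C5–OBz first (benzoic acid opening of a C5–C6 vinyl oxirane). It then cuts the C2 ester, the C2–O bond (an ene oxygenation that moved C2=C3 to C3=C4), and last the two oxirane C–O bonds.
Enabling feature: without the oxygens at C2, C5 and C6, ring C1–C6 is a 1-substituted cyclohexa-2,5-dien-1-ol with a mirror plane through C1 and C4. C2=C3 and C5=C6 are therefore enantiotopic, and C1–OH is allylic to both.
Forward order: the six-membered ring comes ready-made from benzoic acid (Birch reduction). C1–O is added by enolate hydroxylation, and C7 is reduced and benzoylated. The only ring formed is the oxirane, which is opened again in the last step.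
Stereochemistry: a chiral vanadium bishydroxamate selects one alkene (absolute sense, C1), and the metal-bound C1 alkoxide fixes the face (C5, C6). C1–OH then guides singlet oxygen to the same face at C2, and SN2 opening inverts C5 to the trans benzoate.

Key step: step 6

Assumption: the sense of induction of the bishydroxamic acid on a cyclic tertiary dienol cannot be derived safely from acyclic cases. The (R,R)-ligand is written and would be replaced by its equally available (S,S)-antipode if a trial run gives the mirror-image epoxide.

Step 1
Reactants: 1 benzoic acid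
Product: 2 cyclohexa-2,5-diene-1-carboxylic acid
Conditions: Na, NH3(l), EtOH, −78 to −33 °C; NH4Cl; aq HCl, Et2O extraction under N2
Reagents that add atoms: none
Why: Birch reduction, in which the carboxylate directs protonation to C4 and C1, so the unconjugated 2,5-diene should form and no stereocentre arises.

Step 2
Reactants: 2 cyclohexa-2,5-diene-1-carboxylic acid
Product: 3 methyl cyclohexa-2,5-diene-1-carboxylate
Conditions: MeI, KHCO3, DMF, rt
Reagents that add atoms: iodomethane, CI
Why: SN2 O-alkylation of the carboxylate with a base too weak to move the skipped diene into conjugation.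

Step 3
Reactants: 3 methyl cyclohexa-2,5-diene-1-carboxylate
Product: 5 methyl 1-hydroxycyclohexa-2,5-diene-1-carboxylate, via potassium dienolate 4 (not isolated)
Conditions: KN(SiMe3)2, THF, −78 °C; 2-(benzenesulfonyl)-3-phenyloxaziridine, −78 °C; sat. aq NH4Cl
Reagents that add atoms: 2-(benzenesulfonyl)-3-phenyloxaziridine, O=S(=O)(N1OC1c1ccccc1)c1ccccc1
Why: Enolate hydroxylation with an N-sulfonyloxaziridine, in which the cross-conjugated dienolate takes up electrophiles at C1 as in Birch reduction–alkylation, and transfer of a single oxygen gives the alkoxide without a hydroperoxide stage that could fragment to the arene.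

Step 4
Reactants: 5 methyl 1-hydroxycyclohexa-2,5-diene-1-carboxylate
Product: 6 1-(hydroxymethyl)cyclohexa-2,5-dien-1-ol
Conditions: LiAlH4, Et2O, 0 °C; Na2SO4·10H2O; filtered, used crude
Reagents that add atoms: none
Why: Hydride reduction of an ester to the primary alcohol, with isolated alkenes inert at 0 °C and a basic work-up that spares the acid-labile dienol.

Step 5
Reactants: 6 1-(hydroxymethyl)cyclohexa-2,5-dien-1-ol; 7 benzoyl chloride
Product: 8 1-(benzoyloxymethyl)cyclohexa-2,5-dien-1-ol
Conditions: BzCl (1.05 equiv), Et3N, DMAP (cat.), CH2Cl2, −20 °C; NaHCO3 work-up, Et3N-deactivated silica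
Reagents that add atoms: benzoyl chloride (7), O=C(Cl)c1ccccc1
Why: Chemoselective acylation, since the primary C7–OH reacts far faster than the tertiary doubly allylic C1–OH and the amine keeps the medium basic.

Step 6
Reactants: 8 1-(benzoyloxymethyl)cyclohexa-2,5-dien-1-ol; 9 tert-butyl hydroperoxide
Product: 10 (1S,5S,6S)-1-(benzoyloxymethyl)-5,6-epoxycyclohex-2-en-1-ol (oxirane oxygen cis to C1–OH)
Conditions: VO(OiPr)3 (5 mol %), (R,R)-N,N′-dihydroxy-N,N′-bis(diphenylacetyl)cyclohexane-1,2-diamine (10 mol %), tBuOOH (5.5 M in decane, 1.0 equiv), toluene, −20 °C, dark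
Reagents that add atoms: tert-butyl hydroperoxide (9), CC(C)(C)OO
Why: VO(OiPr)3 and the C2-symmetric bishydroxamic acid form a pentavalent vanadium complex that exchanges its remaining alkoxides for the C1 alkoxide of 8 and for the alkyl peroxide, and the activated peroxide oxygen is then handed to the nearby alkene inside this template. The closest known reaction type is the metal/bishydroxamic acid-catalysed hydroxyl-directed asymmetric epoxidation of allylic alcohols, which has been used to desymmetrise dialkenyl carbinols and, on hafnium and tungsten, to epoxidise tertiary allylic alcohols. The oxirane closes by concerted suprafacial addition of that one oxygen across C5=C6, so both C–O bonds form in a single event. C5 and C6 are fixed by the tether, because the oxygen arrives on the face that carries the metal-bound C1–O, whereas C1 becomes stereogenic only through the ligand's choice between the enantiotopic C5=C6 and C2=C3. The step needs group selectivity, mono- over bis-epoxidation and survival of an acid-labile dienol: the benzoate leaves C1–OH as the only binding site, and one equivalent of oxidant limits a second epoxidation, which should in any case consume the minor enantiomer faster and convert it into a separable meso bis-epoxide. The fully ligated metal in toluene at low temperature in the dark keeps Lewis acidity and radical attack on the doubly allylic C4H2 low.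

Step 7
Reactants: 10 (1S,5S,6S)-1-(benzoyloxymethyl)-5,6-epoxycyclohex-2-en-1-ol
Product: 12 (1R,2R,5S,6S)-1-(benzoyloxymethyl)-5,6-epoxycyclohex-3-ene-1,2-diol, via allylic hydroperoxide 11 (not isolated)
Conditions: O2, tetraphenylporphyrin (cat.), visible light, CCl4, 0 °C; then PPh3, 0 °C
Reagents that add atoms: dioxygen, O=O
Why: Schenck ene reaction and phosphine reduction of the hydroperoxide: C1 is quaternary, so the only allylic hydrogens of C2=C3 sit on C4 and oxygen can bond only to C2 while the alkene moves to C3=C4, and in a non-polar solvent hydrogen bonding of the incoming oxygen to C1–OH, helped by C7H2OBz screening the other face, should place C2–O cis to C1–OH (2R).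

Step 8
Reactants: 12 (1R,2R,5S,6S)-1-(benzoyloxymethyl)-5,6-epoxycyclohex-3-ene-1,2-diol; 7 benzoyl chloride
Product: 13 (1R,2R,5S,6S)-2-benzoyloxy-1-(benzoyloxymethyl)-5,6-epoxycyclohex-3-en-1-ol
Conditions: BzCl (1.1 equiv), Et3N, DMAP (cat.), CH2Cl2, 0 °C
Reagents that add atoms: benzoyl chloride (7), O=C(Cl)c1ccccc1
Why: Acylation of the only secondary hydroxyl, since C1–OH is tertiary and C6–O is still masked in the oxirane, so there is no site-selectivity problem and no stereocentre is touched.

Step 9
Reactants: 13 (1R,2R,5S,6S)-2-benzoyloxy-1-(benzoyloxymethyl)-5,6-epoxycyclohex-3-en-1-ol; 1 benzoic acid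
Product: 14 [(1S,2R,5R,6S)-2,5-bis(benzoyloxy)-1,6-dihydroxycyclohex-3-en-1-yl]methyl benzoate (target)
Conditions: PhCO2H (2 equiv), Ti(OiPr)4 (1.5 equiv), CH2Cl2, 0 °C to rt; sat. aq NaHCO3, filtration
Reagents that add atoms: benzoic acid (1), OC(=O)c1ccccc1
Why: Titanium-assisted SN2 opening of a 2,3-epoxy alcohol by a carboxylic acid, in which chelation of titanium between C1–O and the cis oxirane oxygen, allylic activation by C3=C4 and the neopentyl character of C6 all direct benzoate to C5, where backside attack inverts C5 (S to R) and frees C6–OH cis to C1–OH.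

**Compound list**
1 | benzoic acid | OC(=O)c1ccccc1 | starting material
2 | cyclohexa-2,5-diene-1-carboxylic acid | OC(=O)C1C=CCC=C1 | intermediate
3 | methyl cyclohexa-2,5-diene-1-carboxylate | COC(=O)C1C=CCC=C1 | intermediate
4 | potassium dienolate of 3 | COC([O-])=C1C=CCC=C1.[K+] | intermediate
5 | methyl 1-hydroxycyclohexa-2,5-diene-1-carboxylate | COC(=O)C1(O)C=CCC=C1 | intermediate
6 | 1-(hydroxymethyl)cyclohexa-2,5-dien-1-ol | OCC1(O)C=CCC=C1 | intermediate
7 | benzoyl chloride | O=C(Cl)c1ccccc1 | starting material
8 | 1-(benzoyloxymethyl)cyclohexa-2,5-dien-1-ol | O=C(OCC1(O)C=CCC=C1)c1ccccc1 | intermediate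
9 | tert-butyl hydroperoxide | CC(C)(C)OO | starting material
10 | (1S,5S,6S)-1-(benzoyloxymethyl)-5,6-epoxycyclohex-2-en-1-ol | O=C(OC[C@@]1(O)C=CC[C@@H]2O[C@H]12)c1ccccc1 | intermediate
11 | (1S,2R,5S,6S)-1-(benzoyloxymethyl)-5,6-epoxy-2-hydroperoxycyclohex-3-en-1-ol | O=C(OC[C@@]1(O)[C@H](OO)C=C[C@@H]2O[C@H]12)c1ccccc1 | intermediate
12 | (1R,2R,5S,6S)-1-(benzoyloxymethyl)-5,6-epoxycyclohex-3-ene-1,2-diol | O=C(OC[C@@]1(O)[C@H](O)C=C[C@@H]2O[C@H]12)c1ccccc1 | intermediate
13 | (1R,2R,5S,6S)-2-benzoyloxy-1-(benzoyloxymethyl)-5,6-epoxycyclohex-3-en-1-ol | O=C(OC[C@@]1(O)[C@H](OC(=O)c3ccccc3)C=C[C@@H]2O[C@H]12)c1ccccc1 | intermediate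
14 | [(1S,2R,5R,6S)-2,5-bis(benzoyloxy)-1,6-dihydroxycyclohex-3-en-1-yl]methyl benzoate | O=C(OC[C@@]1(O)[C@H](OC(=O)c2ccccc2)C=C[C@@H](OC(=O)c2ccccc2)[C@@H]1O)c1ccccc1 | target

The C1 descriptor alternates between S and R along 10–14 only because the CIP ranking of C2 and C6 changes. The centre itself is never touched after step 6.

**Step count:** 9 steps in total. The longest linear sequence is 9 steps (1 to 14).

**Steps most likely to fail**

Risk 1, step 6. Three processes threaten this step.
- The doubly allylic tertiary C1–O bond may ionise on the Lewis-acidic metal, with loss of water and aromatisation.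
- The doubly allylic C4–H bonds may be attacked by alkoxyl radicals.
- A crowded tertiary alkoxide may bind too loosely for good discrimination of the two alkenes.

Moving the same ligand to Hf(OtBu)4 or WO2(acac)2 would only change the conditions. The fallback changes the oxidation level of C7 and the order of events. It sets out from 5, whose carbonyl group destabilises a cation at C1 and so blocks aromatisation. The directed desymmetrising epoxidation with 9 should give methyl (1R,5S,6S)-5,6-epoxy-1-hydroxycyclohex-2-ene-1-carboxylate F1. NaBH4 in THF/MeOH reduces α-hydroxy esters through an alkoxyborohydride and leaves oxiranes alone, so it should give (1S,5S,6S)-5,6-epoxy-1-(hydroxymethyl)cyclohex-2-en-1-ol F2. Primary-selective benzoylation with 7 comes back to the route at 10. This path also avoids isolating the labile dienols 6 and 8.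

Risk 2, step 7. The ene reaction of a cis-disubstituted alkene bearing withdrawing allylic oxygen may be too slow, so that photodegradation competes. Oxygen may also approach the face opposite to C1–OH. The fallback exchanges the roles of the two alkenes, so that no ene reaction is needed.
- It sets out from 8 and uses the antipodal ligand in the same epoxidation to give the mirror-image epoxide ent-10 F3. In target numbering this is a C2–C3 oxirane cis to C1–OH with the alkene at C5=C6.
- PhSeSePh/NaBH4 in EtOH should open it at C3, remote from the quaternary C1, to the trans hydroxy selenide F4.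
- H2O2 gives the selenoxide F5, whose syn elimination runs away from the carbinol carbon to (1R,2R)-1-(benzoyloxymethyl)cyclohexa-3,5-diene-1,2-diol F6.
- Benzoylation of its only secondary hydroxyl with 7 gives the C2 benzoate F7.
- VO(acac)2 with 9 then delivers oxygen from C1–OH to the adjacent C5=C6, because C3=C4 is only homoallylic and is deactivated by the allylic benzoate. The sequence comes back to the route at 13.

Risk 3, step 3. The very electron-rich dienolate may transfer an electron or a hydride to the oxidant and aromatise. It may also react at C4, or add to the sulfonimine that is released. The fallback leaves anion chemistry. It sets out from 4, which is trapped with Me3SiCl as the trimethylsilyl ketene acetal F8. A Rubottom oxidation (mCPBA, NaHCO3, CH2Cl2, −20 °C) should epoxidise the electron-rich exocyclic alkene selectively. After silyl migration this gives methyl 1-(trimethylsilyloxy)cyclohexa-2,5-diene-1-carboxylate F9. K2CO3 in MeOH removes the silyl group and comes back to the route at 5.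

**Further compounds**
F1 | step 6 | methyl (1R,5S,6S)-5,6-epoxy-1-hydroxycyclohex-2-ene-1-carboxylate | COC(=O)[C@@]1(O)C=CC[C@@H]2O[C@H]12
F2 | step 6 | (1S,5S,6S)-5,6-epoxy-1-(hydroxymethyl)cyclohex-2-en-1-ol | OC[C@@]1(O)C=CC[C@@H]2O[C@H]12
F3 | step 7 | ent-10, (1R,2R,3R)-1-(benzoyloxymethyl)-2,3-epoxycyclohex-5-en-1-ol in target numbering | O=C(OC[C@@]1(O)[C@@H]2O[C@@H]2CC=C1)c1ccccc1
F4 | step 7 | (1R,2S,3S)-1-(benzoyloxymethyl)-3-(phenylselanyl)cyclohex-5-ene-1,2-diol | O=C(OC[C@@]1(O)[C@H](O)[C@@H]([Se]c2ccccc2)CC=C1)c1ccccc1
F5 | step 7 | selenoxide of F4 | O=C(OC[C@@]1(O)[C@H](O)[C@@H]([Se](=O)c2ccccc2)CC=C1)c1ccccc1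
F6 | step 7 | (1R,2R)-1-(benzoyloxymethyl)cyclohexa-3,5-diene-1,2-diol | O=C(OC[C@@]1(O)[C@H](O)C=CC=C1)c1ccccc1
F7 | step 7 | (1R,2R)-2-benzoyloxy-1-(benzoyloxymethyl)cyclohexa-3,5-dien-1-ol | O=C(OC[C@@]1(O)[C@H](OC(=O)c2ccccc2)C=CC=C1)c1ccccc1
F8 | step 3 | [(cyclohexa-2,5-dien-1-ylidene)(methoxy)methoxy]trimethylsilane | COC(O[Si](C)(C)C)=C1C=CCC=C1
F9 | step 3 | methyl 1-(trimethylsilyloxy)cyclohexa-2,5-diene-1-carboxylate | COC(=O)C1(O[Si](C)(C)C)C=CCC=C1
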